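The rate constants were chosen freely, and the outcome is calculated.

A one-step world is easy: one arrow, one product, and a longer wait gives more of it. The meeting had before it a flask whose product is itself consumed, and it opened with the charges, the steps and the questions.

common to all: starting material 0.36 M; time 15 h
- midnight: catalyst 25 mM
- dusk: catalyst 50 mM

    starting material + catalyst → catalyst + target (k1 = 0.125 /M/min)
    starting material → side product (k2 = 0.00141 /min)
    catalyst + target → catalyst + over-reaction product (k3 = 0.0355 /M/min)

* which of the two there is more of at the end, midnight (target / over-reaction product)
* which of the two there is more of at the end, dusk (target / over-reaction product)
* amount of target at the end, in percent of the starting material charged, midnight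
* amount of target at the end, in percent of the starting material charged, dusk

I spoke first. I said that the catalyst stands on both sides of its arrows, so [catalyst] stays as charged and each rate follows one changing concentration: the steps are pseudo-first-order. I proposed to carry the target's loss constant L, the constant of the step from target to over-reaction product times [catalyst], 8.87 × 10⁻⁴ /min for midnight.

In the midnight flask, I went on, target is made with a, the constant of its making step times [catalyst], 0.00313 /min. Starting material falls with b, which is a plus the constant of the side step, 0.00453 /min. Since starting material falls faster than target is lost, I argued that the midnight run ends as a slow decay of target. The fraction of target is a/(b − L) × (exp(−Lt) − exp(−bt)). That gave me 37.1 % of target. Over-reaction product, which is what the making step has delivered less that target, came to 30.6 %, so at midnight target leads.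

For dusk I noted that twice the catalyst takes a to 0.00625 /min and L to 0.00177 /min, but b only to 0.00766 /min. The same line gave dusk target 21.4 % and over-reaction product 60.1 %, so there over-reaction product leads.

The maker of the forecast then named target for midnight and over-reaction product for dusk, with target at 37.1 % and 21.4 %, holding that “doubling the catalyst speeds both catalysed steps but not the side reaction”. My target figures stood level with these.

The simulation gave, at midnight, target 37.1 % and over-reaction product 30.6 %, so target leads. At dusk it gave 21.4 % and 60.1 %, so over-reaction product leads.

In the midnight flask, Lt over 15 h comes to 0.799, and exp(−Lt) is 45.0 %. The neighbouring flask is the midnight recipe with 0.062 M of catalyst, read at 15.0 h. In that flask L is 0.00220 /min and Lt is 1.98, so exp(−Lt) is 13.8 %. With a at 0.00775 /min and b at 0.00916 /min, the same line gives target 15.3 %. Simulated, that neighbouring flask holds 15.3 % of target, 15.4 % of side product and 69.3 % of over-reaction product.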